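**Retrosynthetic overview**

1. The target is (13S)-15-acetoxylabd-7-en-17-oic acid (labdane numbering: ring A = C1–C5 and C10, ring B = C5–C10, side chain C11–C16 on C9, C17 on C8, C20 on C10). Late disconnections are the C17 acid (from a C17 silyl ether, with the ring double bond moved from C6=C7 into conjugation) and the C11–C12 bond (Wittig reaction of a C11 aldehyde with a C12–C15 ylide from (R)-2-methylsuccinate, then hydrogenation).
2. The remaining 6-ene bicycle with a carbonyl at C11 is the retron of an intramolecular Diels–Alder reaction; cutting C5–C10 and C8–C9 gives an acyclic (2E,8E,10E)-trienoyl oxazolidinone.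
3. Enabling feature: in ring B the ring-fusion atoms C5 and C10 are adjacent, C9 carries a carbon (C11) that can serve as an activating carbonyl, and C8 carries a one-carbon group (C17) through which the C6=C7 bond of the cycloadduct can later be moved to C7=C8. Hence C5=C6–C7=C8 is the diene, C9=C10 the dienophile, and C1–C4 of ring A (with the gem-dimethyl C4) the four-atom tether.
4. Ring order: no ring exists before the key step; rings A and B close together in it (ring A through the tether when C5–C10 forms, ring B as the new cyclohexene), and C5, C9 and C10 are set under control of an Evans auxiliary.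
5. The triene is built linearly from 5-chloro-2,2-dimethylpentanenitrile: acetylide displacement, Horner–Wadsworth–Emmons dienoate, and zirconium-catalysed carboalumination–carboxylation for the (E)-C9=C10 unit carrying C20.

Key step: step 8

Remark: 5-chloro-2,2-dimethylpentanenitrile, triethyl 4-phosphonocrotonate, (S)-4-benzyloxazolidin-2-one and (R)-2-methylsuccinic acid 4-methyl ester are taken as catalogue chemicals; bicyclic compounds are named with labdane numbering, β meaning the face of the C20 methyl group.

**Route**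

Step 1
Reactants: 1 5-chloro-2,2-dimethylpentanenitrile
Product: 2 2,2-dimethylhept-6-ynenitrile
Conditions: LiC≡CH·H2NCH2CH2NH2, NaI (cat.), DMSO, 10 °C → rt
Reagents that add atoms: lithium acetylide, [Li+].[C-]#C
Why: SN2 alkynylation of a primary alkyl chloride by lithium acetylide (iodide-assisted) should proceed cleanly because the tertiary nitrile has no α-hydrogen and is too hindered for addition, and no stereocentre is involved.

Step 2
Reactants: 2 2,2-dimethylhept-6-ynenitrile
Product: 3 2,2-dimethylhept-6-ynal
Conditions: i-Bu2AlH (1.2 equiv), CH2Cl2, −78 °C; then 1 M aq. HCl, 0 °C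
Reagents that add atoms: water, O
Why: DIBAL-H partial reduction of a nitrile stops after one hydride transfer at −78 °C and acidic work-up should release the non-enolisable neopentyl aldehyde, the terminal alkyne being inert under these conditions.

Step 3
Reactants: 3 2,2-dimethylhept-6-ynal; 4 triethyl (E)-4-phosphonocrotonate
Product: 5 ethyl (2E,4E)-6,6-dimethylundeca-2,4-dien-10-ynoate
Conditions: LiN(SiMe3)2, THF, −78 °C; then 3, −78 → 0 °C
Reagents that add atoms: none
Why: Vinylogous Horner–Wadsworth–Emmons olefination of a non-enolisable aldehyde with the lithiated phosphonocrotonate should give the (2E,4E)-dienoate, the new C5=C6 bond (labdane numbering) forming E under the usual thermodynamic control of stabilised phosphonates and the C7=C8 bond keeping the E geometry of the reagent.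

Step 4
Reactants: 5 ethyl (2E,4E)-6,6-dimethylundeca-2,4-dien-10-ynoate
Product: 6 (2E,4E)-6,6-dimethylundeca-2,4-dien-10-yn-1-ol
Conditions: i-Bu2AlH (2.3 equiv), CH2Cl2, −78 → 0 °C; Rochelle salt work-up
Reagents that add atoms: none
Why: DIBAL-H reduction of a dienoate at low temperature is a reliable 1,2-reduction to the dienyl alcohol that leaves the diene geometry and the alkyne untouched.

Step 5
Reactants: 6 (2E,4E)-6,6-dimethylundeca-2,4-dien-10-yn-1-ol
Product: 7 tert-butyl{[(2E,4E)-6,6-dimethylundeca-2,4-dien-10-yn-1-yl]oxy}diphenylsilane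
Conditions: TBDPSCl, imidazole, CH2Cl2, 0 °C → rt
Reagents that add atoms: tert-butyl(chloro)diphenylsilane, CC(C)(C)[Si](Cl)(c1ccccc1)c1ccccc1
Why: Imidazole-mediated silylation of the primary alcohol installs a bulky, weakly Lewis-basic TBDPS ether that is expected to survive Me3Al, n-BuLi, Me2AlCl and LiBH4 in the following steps.

Step 6
Reactants: 7 tert-butyl{[(2E,4E)-6,6-dimethylundeca-2,4-dien-10-yn-1-yl]oxy}diphenylsilane
Product: 10 (2E,8E,10E)-12-[(tert-butyldiphenylsilyl)oxy]-3,7,7-trimethyldodeca-2,8,10-trienoic acid, via alkenyldimethylalane 8 (not isolated), via lithium alkenylalanate 9 (not isolated)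
Conditions: Me3Al (2.5 equiv), Cp2ZrCl2 (0.25 equiv), CH2Cl2, 0 °C → rt; volatiles removed; n-BuLi (1.0 equiv), THF/hexane, −78 °C; CO2 (g), −78 °C → rt; aq. HCl
Reagents that add atoms: trimethylaluminium, C[Al](C)C; carbon dioxide, O=C=O
Why: Negishi zirconium-catalysed carboalumination adds methyl and aluminium syn across the terminal alkyne with methyl on the internal carbon, and carboxylation of the derived alanate with retention should give only the (2E)-3-methyl-2-enoic acid, which fixes the later cis relationship of C20 and C11.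

Step 7
Reactants: 10 (2E,8E,10E)-12-[(tert-butyldiphenylsilyl)oxy]-3,7,7-trimethyldodeca-2,8,10-trienoic acid; 11 (S)-4-benzyloxazolidin-2-one
Product: 13 (S)-4-benzyl-3-{(2E,8E,10E)-12-[(tert-butyldiphenylsilyl)oxy]-3,7,7-trimethyldodeca-2,8,10-trienoyl}oxazolidin-2-one, via mixed pivalic anhydride 12 (not isolated)
Conditions: t-BuCOCl, Et3N, THF, −20 °C; then 11, LiCl, −20 °C → rt
Reagents that add atoms: none
Why: N-Acylation of the oxazolidinone through the mixed pivalic anhydride (Et3N/LiCl protocol) is mild enough to keep the β,β-disubstituted enoyl unit conjugated and E, and it does not touch the stereocentre of the auxiliary.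

Step 8
Reactants: 13 (S)-4-benzyl-3-{(2E,8E,10E)-12-[(tert-butyldiphenylsilyl)oxy]-3,7,7-trimethyldodeca-2,8,10-trienoyl}oxazolidin-2-one
Product: 14 (S)-4-benzyl-3-{17-[(tert-butyldiphenylsilyl)oxy]-12,13,14,15,16-pentanorlabd-6-en-11-oyl}oxazolidin-2-one (trans-fused; 5α,8α,9α-H; 10β-methyl)
Conditions: Me2AlCl (1.6 equiv), CH2Cl2, −30 → 0 °C
Reagents that add atoms: none
Why: Two-point binding of the imide carbonyls to the aluminium Lewis acid holds the enoyl group s-cis and lowers its LUMO, and the tethered (8E,10E)-diene then adds across C9=C10 in a concerted, asynchronous [4+2] cycloaddition (type 1 intramolecular Diels–Alder reaction); the closest known reaction type is the Me2AlCl-promoted, auxiliary-controlled cyclisation of (E,E,E)-trienoyl oxazolidinones to trans-fused hydrindenes and octalins. Ring A closes as the six-membered carbocycle spanned by the four-atom tether C1–C4 when the C5–C10 bond joins the inner diene terminus to the β-carbon of the dienophile, and ring B closes as the cyclohexene of the cycloaddition through the C5–C10 and C8–C9 bonds. The C9/C10 relationship (C11 cis to C20) follows from the (E)-geometry of the dienophile; the trans ring fusion at C5/C10 and the 8β-substituent follow from the endo transition state, in which the bound carbonyl lies under the diene and the tether adopts a chair. The absolute configuration comes from the benzyl group of the (S)-auxiliary, which covers the Re face of C9 so that the diene adds to the C9-Si/C10-Re face. The step needs endo over exo selectivity, one π-face and enough reactivity at the β,β-disubstituted C10: the Lewis acid complex secures the first two, and the strong activation together with the gem-dimethyl group at C4 (Thorpe–Ingold effect) should help the congested C5–C10 bond to form.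

Step 9
Reactants: 14 Diels–Alder adduct imide
Product: 15 17-[(tert-butyldiphenylsilyl)oxy]-12,13,14,15,16-pentanorlabd-6-en-11-ol (5α,8α,9α-H)
Conditions: LiBH4 (2 equiv), H2O (1 equiv), Et2O, 0 °C
Reagents that add atoms: none
Why: Reductive cleavage of an N-acyloxazolidinone with LiBH4 in wet ether should deliver hydride to the exocyclic carbonyl, releasing the C11 alcohol and the recoverable auxiliary while the ring alkene, the silyl ether and all stereocentres stay untouched.

Step 10
Reactants: 15 17-[(tert-butyldiphenylsilyl)oxy]-12,13,14,15,16-pentanorlabd-6-en-11-ol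
Product: 16 17-[(tert-butyldiphenylsilyl)oxy]-12,13,14,15,16-pentanorlabd-6-en-11-al (5α,8α,9α-H)
Conditions: Dess–Martin periodinane, NaHCO3, CH2Cl2, 0 °C → rt
Reagents that add atoms: none
Why: Dess–Martin oxidation under bicarbonate buffering gives the aldehyde without base, so that C9, whose 9β (equatorial) formyl group is in any case the more stable arrangement, is not epimerised.

Step 11
Reactants: 17 (R)-4-methoxy-2-methyl-4-oxobutanoic acid
Product: 18 methyl (R)-4-hydroxy-3-methylbutanoate
Conditions: BH3·SMe2 (1.1 equiv), THF, 0 °C → rt; MeOH quench; used crude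
Reagents that add atoms: none
Why: Chemoselective borane reduction of a carboxylic acid in the presence of a methyl ester differentiates the two ends of the four-carbon unit without touching its stereocentre, the future C13.

Step 12
Reactants: 18 methyl (R)-4-hydroxy-3-methylbutanoate
Product: 19 methyl (R)-4-iodo-3-methylbutanoate
Conditions: I2, PPh3, imidazole, CH2Cl2, 0 °C → rt
Reagents that add atoms: iodine, II
Why: Appel-type iodination (PPh3/I2/imidazole) converts the primary alcohol into the iodide by SN2 at CH2, not at the stereocentre, and intercepts the γ-hydroxy ester before it can lactonise.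

Step 13
Reactants: 19 methyl (R)-4-iodo-3-methylbutanoate
Product: 20 (R)-4-iodo-3-methylbutan-1-ol
Conditions: i-Bu2AlH (2.2 equiv), CH2Cl2, −78 → −20 °C; Rochelle salt work-up; used at once
Reagents that add atoms: none
Why: DIBAL-H reduction of the ester to the primary alcohol tolerates the primary iodide at low temperature, and the iodo alcohol is carried on at once so that cyclisation to 3-methyltetrahydrofuran does not intervene.

Step 14
Reactants: 20 (R)-4-iodo-3-methylbutan-1-ol
Product: 21 [(R)-4-hydroxy-2-methylbutyl]triphenylphosphonium iodide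
Conditions: PPh3 (1.2 equiv), MeCN, 80 °C, dark
Reagents that add atoms: triphenylphosphine, c1ccc(cc1)P(c1ccccc1)c1ccccc1
Why: Quaternisation of PPh3 by the primary iodide (SN2) gives the ω-hydroxyalkylphosphonium salt, a class of Wittig reagents that is used without protection of the hydroxyl group.

Step 15
Reactants: 16 17-[(tert-butyldiphenylsilyl)oxy]-12,13,14,15,16-pentanorlabd-6-en-11-al; 21 [(R)-4-hydroxy-2-methylbutyl]triphenylphosphonium iodide
Product: 23 (11Z,13R)-17-[(tert-butyldiphenylsilyl)oxy]labda-6,11-dien-15-ol, via oxido ylide 22 (not isolated)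
Conditions: 21 (2.0 equiv), NaN(SiMe3)2 (4.0 equiv), THF, −78 → 0 °C; then 16, −78 °C → rt
Reagents that add atoms: none
Why: Wittig olefination with the non-stabilised oxido ylide should give mainly the (11Z)-alkene, whose geometry is irrelevant because the bond is hydrogenated in step 20, while C13 (β to phosphorus and not acidic) and the shielded, thermodynamically preferred 9β-aldehyde centre keep their configurations.

Step 16
Reactants: 23 (11Z,13R)-17-[(tert-butyldiphenylsilyl)oxy]labda-6,11-dien-15-ol
Product: 24 (11Z,13R)-17-[(tert-butyldiphenylsilyl)oxy]labda-6,11-dien-15-yl acetate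
Conditions: Ac2O, pyridine, DMAP (cat.), CH2Cl2, rt
Reagents that add atoms: acetic anhydride, CC(=O)OC(C)=O
Why: DMAP-catalysed acetylation of the only free hydroxyl group, the primary C15 alcohol, installs the acetate of the target.

Step 17
Reactants: 24 (11Z,13R)-17-[(tert-butyldiphenylsilyl)oxy]labda-6,11-dien-15-yl acetate
Product: 25 (11Z,13R)-17-hydroxylabda-6,11-dien-15-yl acetate
Conditions: HF·pyridine, pyridine, THF, 0 °C → rt
Reagents that add atoms: none
Why: Fluoride-mediated desilylation with buffered HF·pyridine removes the primary TBDPS ether without hydrolysing the acetate or affecting the alkenes and stereocentres.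

Step 18
Reactants: 25 (11Z,13R)-17-hydroxylabda-6,11-dien-15-yl acetate
Product: 27 (11Z,13R)-17-oxolabda-7,11-dien-15-yl acetate, via β,γ-unsaturated aldehyde 26 (not isolated)
Conditions: Dess–Martin periodinane, NaHCO3, CH2Cl2, 0 °C → rt; then DBU (3 equiv), rt
Reagents that add atoms: none
Why: Dess–Martin oxidation gives the β,γ-unsaturated aldehyde, which DBU isomerises through its dienolate (deprotonation at C8, reprotonation at C6) into the conjugated trisubstituted enal as the thermodynamic sink, erasing the C8 centre as planned and leaving C9, which is not vinylogously acidified, untouched.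

Step 19
Reactants: 27 (11Z,13R)-17-oxolabda-7,11-dien-15-yl acetate
Product: 28 (11Z,13R)-15-acetoxylabda-7,11-dien-17-oic acid
Conditions: NaClO2, NaH2PO4, 2-methyl-2-butene, t-BuOH/H2O, 0 °C → rt
Reagents that add atoms: sodium chlorite, [Na+].[O-]Cl=O
Why: Pinnick oxidation with NaClO2 converts the hindered enal into the acid under mildly acidic buffered conditions, 2-methyl-2-butene scavenging hypochlorous acid so that the alkenes and the acetate survive.

Step 20
Reactants: 28 (11Z,13R)-15-acetoxylabda-7,11-dien-17-oic acid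
Product: 29 (13S)-15-acetoxylabd-7-en-17-oic acid (5S,9R,10S,13S), the target
Conditions: H2 (3 atm), RhCl(PPh3)3 (10 mol %), benzene/EtOH 1:1, rt
Reagents that add atoms: none
Why: Homogeneous hydrogenation with Wilkinson's catalyst, RhCl(PPh3)3, should saturate the disubstituted C11=C12 bond while sparing the trisubstituted conjugated C7=C8 bond and, unlike heterogeneous palladium, should not migrate the double bond toward the allylic C13 centre, whose geometry is kept (its descriptor changes from R to S only because the CIP priorities change).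

**Compound list**

1 | 5-chloro-2,2-dimethylpentanenitrile | N#CC(C)(C)CCCCl | starting material
2 | 2,2-dimethylhept-6-ynenitrile | N#CC(C)(C)CCCC#C | intermediate
3 | 2,2-dimethylhept-6-ynal | O=CC(C)(C)CCCC#C | intermediate
4 | triethyl (E)-4-phosphonocrotonate | CCOC(=O)/C=C/CP(=O)(OCC)OCC | starting material
5 | ethyl (2E,4E)-6,6-dimethylundeca-2,4-dien-10-ynoate | CCOC(=O)/C=C/C=C/C(C)(C)CCCC#C | intermediate
6 | (2E,4E)-6,6-dimethylundeca-2,4-dien-10-yn-1-ol | OC/C=C/C=C/C(C)(C)CCCC#C | intermediate
7 | tert-butyl{[(2E,4E)-6,6-dimethylundeca-2,4-dien-10-yn-1-yl]oxy}diphenylsilane | C#CCCCC(C)(C)/C=C/C=C/CO[Si](c1ccccc1)(c1ccccc1)C(C)(C)C | intermediate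
8 | [(1E,7E,9E)-11-{[tert-butyl(diphenyl)silyl]oxy}-2,6,6-trimethylundeca-1,7,9-trien-1-yl]dimethylalane | C[Al](C)/C=C(\C)CCCC(C)(C)/C=C/C=C/CO[Si](c1ccccc1)(c1ccccc1)C(C)(C)C | intermediate
9 | lithium butyl[(1E,7E,9E)-11-{[tert-butyl(diphenyl)silyl]oxy}-2,6,6-trimethylundeca-1,7,9-trien-1-yl]dimethylalanate | [Li+].CCCC[Al-](C)(C)/C=C(\C)CCCC(C)(C)/C=C/C=C/CO[Si](c1ccccc1)(c1ccccc1)C(C)(C)C | intermediate
10 | (2E,8E,10E)-12-[(tert-butyldiphenylsilyl)oxy]-3,7,7-trimethyldodeca-2,8,10-trienoic acid | OC(=O)/C=C(\C)CCCC(C)(C)/C=C/C=C/CO[Si](c1ccccc1)(c1ccccc1)C(C)(C)C | intermediate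
11 | (S)-4-benzyloxazolidin-2-one | O=C1N[C@@H](Cc2ccccc2)CO1 | starting material
12 | (2E,8E,10E)-12-[(tert-butyldiphenylsilyl)oxy]-3,7,7-trimethyldodeca-2,8,10-trienoic pivalic anhydride | CC(C)(C)C(=O)OC(=O)/C=C(\C)CCCC(C)(C)/C=C/C=C/CO[Si](c1ccccc1)(c1ccccc1)C(C)(C)C | intermediate
13 | (S)-4-benzyl-3-{(2E,8E,10E)-12-[(tert-butyldiphenylsilyl)oxy]-3,7,7-trimethyldodeca-2,8,10-trienoyl}oxazolidin-2-one | O=C1OC[C@H](Cc2ccccc2)N1C(=O)/C=C(\C)CCCC(C)(C)/C=C/C=C/CO[Si](c1ccccc1)(c1ccccc1)C(C)(C)C | intermediate
14 | (S)-4-benzyl-3-{17-[(tert-butyldiphenylsilyl)oxy]-12,13,14,15,16-pentanorlabd-6-en-11-oyl}oxazolidin-2-one (trans-fused; 5α,8α,9α-H; 10β-methyl) | O=C1OC[C@H](Cc2ccccc2)N1C(=O)[C@H]1[C@@H](CO[Si](c2ccccc2)(c2ccccc2)C(C)(C)C)C=C[C@H]2C(C)(C)CCC[C@]12C | intermediate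
15 | 17-[(tert-butyldiphenylsilyl)oxy]-12,13,14,15,16-pentanorlabd-6-en-11-ol (5α,8α,9α-H) | OC[C@H]1[C@@H](CO[Si](c2ccccc2)(c2ccccc2)C(C)(C)C)C=C[C@H]2C(C)(C)CCC[C@]12C | intermediate
16 | 17-[(tert-butyldiphenylsilyl)oxy]-12,13,14,15,16-pentanorlabd-6-en-11-al (5α,8α,9α-H) | O=C[C@H]1[C@@H](CO[Si](c2ccccc2)(c2ccccc2)C(C)(C)C)C=C[C@H]2C(C)(C)CCC[C@]12C | intermediate
17 | (R)-4-methoxy-2-methyl-4-oxobutanoic acid | COC(=O)C[C@@H](C)C(=O)O | starting material
18 | methyl (R)-4-hydroxy-3-methylbutanoate | COC(=O)C[C@@H](C)CO | intermediate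
19 | methyl (R)-4-iodo-3-methylbutanoate | COC(=O)C[C@@H](C)CI | intermediate
20 | (R)-4-iodo-3-methylbutan-1-ol | OCC[C@@H](C)CI | intermediate
21 | [(R)-4-hydroxy-2-methylbutyl]triphenylphosphonium iodide | OCC[C@@H](C)C[P+](c1ccccc1)(c1ccccc1)c1ccccc1.[I-] | intermediate
22 | sodium (R)-3-methyl-4-(triphenyl-λ5-phosphanylidene)butan-1-olate | [Na+].[O-]CC[C@@H](C)C=P(c1ccccc1)(c1ccccc1)c1ccccc1 | intermediate
23 | (11Z,13R)-17-[(tert-butyldiphenylsilyl)oxy]labda-6,11-dien-15-ol (5α,8α,9α-H) | OCC[C@@H](C)/C=C\[C@H]1[C@@H](CO[Si](c2ccccc2)(c2ccccc2)C(C)(C)C)C=C[C@H]2C(C)(C)CCC[C@]12C | intermediate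
24 | (11Z,13R)-17-[(tert-butyldiphenylsilyl)oxy]labda-6,11-dien-15-yl acetate | CC(=O)OCC[C@@H](C)/C=C\[C@H]1[C@@H](CO[Si](c2ccccc2)(c2ccccc2)C(C)(C)C)C=C[C@H]2C(C)(C)CCC[C@]12C | intermediate
25 | (11Z,13R)-17-hydroxylabda-6,11-dien-15-yl acetate | CC(=O)OCC[C@@H](C)/C=C\[C@H]1[C@@H](CO)C=C[C@H]2C(C)(C)CCC[C@]12C | intermediate
26 | (11Z,13R)-17-oxolabda-6,11-dien-15-yl acetate (8α-H) | CC(=O)OCC[C@@H](C)/C=C\[C@H]1[C@@H](C=O)C=C[C@H]2C(C)(C)CCC[C@]12C | intermediate
27 | (11Z,13R)-17-oxolabda-7,11-dien-15-yl acetate | CC(=O)OCC[C@@H](C)/C=C\[C@H]1C(C=O)=CC[C@H]2C(C)(C)CCC[C@]12C | intermediate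
28 | (11Z,13R)-15-acetoxylabda-7,11-dien-17-oic acid | CC(=O)OCC[C@@H](C)/C=C\[C@H]1C(C(=O)O)=CC[C@H]2C(C)(C)CCC[C@]12C | intermediate
29 | (13S)-15-acetoxylabd-7-en-17-oic acid (5S,9R,10S,13S) | CC(=O)OCC[C@@H](C)CC[C@H]1C(C(=O)O)=CC[C@H]2C(C)(C)CCC[C@]12C | target

**Step count and risks**

Total step count: 20. Longest linear sequence: 16 steps (steps 1–10 and 15–20); steps 11–14 make the side-chain phosphonium salt.

The three steps most likely to fail:

1. Step 8 (key cycloaddition). The cycloaddition may stall or lose selectivity. The C5–C10 bond joins a fully substituted β-carbon to a carbon next to the quaternary C4, and a syn-diaxial methyl/methyl contact (C20 against the 4β-methyl) develops in the endo transition state. On warming, methyl transfer from aluminium to C10, leakage through the exo (cis-fused) pathway or ionisation of the dienylic silyl ether could take over. Fallback: set out from alkyne 7, run the carboalumination of step 6 to alane 8, but quench with paraformaldehyde to obtain (2E,8E,10E)-12-[(tert-butyldiphenylsilyl)oxy]-3,7,7-trimethyldodeca-2,8,10-trien-1-ol F1. Oxidation with MnO2 (CH2Cl2, rt) gives (2E,8E,10E)-12-[(tert-butyldiphenylsilyl)oxy]-3,7,7-trimethyldodeca-2,8,10-trienal F2. F2 is then cyclised under amine-salt (LUMO-lowering) catalysis with (2S,5S)-5-benzyl-2-tert-butyl-3-methylimidazolidin-4-one trifluoroacetate (20 mol %, MeCN/H2O, −20 °C → rt). The benzyl and tert-butyl groups of this catalyst are expected to leave the same C10-Re face open, and its endo preference should again give the trans ring fusion. This delivers aldehyde 16 directly, so the route is rejoined at 16 and steps 7–10 fall away.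

2. Step 9 (removal of the auxiliary). Hydride may attack the ring carbonyl of the oxazolidinone instead of the exocyclic one, because the exocyclic carbonyl is flanked by the quaternary C10 and the substituted C8; this endocyclic cleavage would open the auxiliary and consume the adduct. Fallback: from 14, LiOH/H2O2 (THF/H2O, 0 °C), in which the hydroperoxide anion selects the exocyclic carbonyl, gives 17-[(tert-butyldiphenylsilyl)oxy]-12,13,14,15,16-pentanorlabd-6-en-11-oic acid F3 and the free auxiliary. LiAlH4 (THF, 0 °C) then reduces F3 to alcohol 15, where the route is rejoined.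

3. Step 15 (Wittig coupling). The aggregated, sparingly soluble dianionic oxido ylide may add too slowly to the shielded aldehyde, so that deprotonation at C9 (epimerisation, self-condensation) or simple recovery of the aldehyde competes. Fallback: from iodo alcohol 20, TBSCl/imidazole (CH2Cl2) gives (R)-tert-butyl(4-iodo-3-methylbutoxy)dimethylsilane F4, and PPh3 (MeCN, 80 °C) gives [(R)-4-{[tert-butyl(dimethyl)silyl]oxy}-2-methylbutyl]triphenylphosphonium iodide F5. One equivalent of NaN(SiMe3)2 (THF, −78 → 0 °C) turns F5 into the neutral, soluble (R)-{4-[(tert-butyldimethylsilyl)oxy]-2-methylbutylidene}triphenylphosphorane F6, which with aldehyde 16 gives (11Z,13R)-15-[(tert-butyldimethylsilyl)oxy]-17-[(tert-butyldiphenylsilyl)oxy]labda-6,11-diene F7. Pyridinium p-toluenesulfonate in MeOH (rt) removes the primary TBS ether selectively and returns alcohol 23, where the route is rejoined.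

Further compounds
F1 | step 8 | (2E,8E,10E)-12-[(tert-butyldiphenylsilyl)oxy]-3,7,7-trimethyldodeca-2,8,10-trien-1-ol | OC/C=C(\C)CCCC(C)(C)/C=C/C=C/CO[Si](c1ccccc1)(c1ccccc1)C(C)(C)C
F2 | step 8 | (2E,8E,10E)-12-[(tert-butyldiphenylsilyl)oxy]-3,7,7-trimethyldodeca-2,8,10-trienal | O=C/C=C(\C)CCCC(C)(C)/C=C/C=C/CO[Si](c1ccccc1)(c1ccccc1)C(C)(C)C
F3 | step 9 | 17-[(tert-butyldiphenylsilyl)oxy]-12,13,14,15,16-pentanorlabd-6-en-11-oic acid (5α,8α,9α-H) | OC(=O)[C@H]1[C@@H](CO[Si](c2ccccc2)(c2ccccc2)C(C)(C)C)C=C[C@H]2C(C)(C)CCC[C@]12C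
F4 | step 15 | (R)-tert-butyl(4-iodo-3-methylbutoxy)dimethylsilane | CC(C)(C)[Si](C)(C)OCC[C@@H](C)CI
F5 | step 15 | [(R)-4-{[tert-butyl(dimethyl)silyl]oxy}-2-methylbutyl]triphenylphosphonium iodide | CC(C)(C)[Si](C)(C)OCC[C@@H](C)C[P+](c1ccccc1)(c1ccccc1)c1ccccc1.[I-]
F6 | step 15 | (R)-{4-[(tert-butyldimethylsilyl)oxy]-2-methylbutylidene}triphenylphosphorane | CC(C)(C)[Si](C)(C)OCC[C@@H](C)C=P(c1ccccc1)(c1ccccc1)c1ccccc1
F7 | step 15 | (11Z,13R)-15-[(tert-butyldimethylsilyl)oxy]-17-[(tert-butyldiphenylsilyl)oxy]labda-6,11-diene | CC(C)(C)[Si](C)(C)OCC[C@@H](C)/C=C\[C@H]1[C@@H](CO[Si](c2ccccc2)(c2ccccc2)C(C)(C)C)C=C[C@H]2C(C)(C)CCC[C@]12C
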